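**Retrosynthetic overview** (prostanoid numbering: C1 ester carbon, C8–C12 ring, C13–C20 octadienyl chain)

1. Target ⇐ triol 24: both acetates and the C7=C8 alkene come last (acetylation, then E1cB loss of a C7 acetate); the C7 carbinol is a temporary stereocentre.
2. Aldol 23 ⇐ C12–C13: (2Z,5Z)-octa-2,5-dienylbarium 20 + (Z)-5-ylidenefuran-2(5H)-one 19; addition to the lactone carbonyl, ring opening and C8→C12 aldol closure in one operation.
3. Enabling feature: the ring C8–C9(=O)–C10=C11–C12(OH) is the aldol form of a cis-ene-1,4-dione, which is the opened adduct of a nucleophile with a furanone whose lactone carbonyl is C12, ring alkene C10=C11, O-bearing ring carbon C9 and exocyclic carbon C8; the 7R alkoxide next to C8 steers the closure.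
4. 19 ⇐ (Z)-3-iodoacrylic acid + enynol 16 (Pd/Cu coupling–lactonisation); 16 ⇐ Z-enal 12 + ethynyltrimethylsilane; 12 ⇐ ynone 8 (transfer hydrogenation sets C4, Lindlar sets 5Z).
5. Rings: furanone first (step 11), then the cyclopentenone (step 12) at the expense of the furanone; no ring is formed afterwards.

Key step: step 12

Remarks on the chemistry:
- Assumption: in step 9 the (S,S)-ProPhenol–zinc catalyst is taken to add the alkynyl group to the Si face of the (Z)-enal (giving 7R); if the sense of induction is the reverse, the (R,R)-ligand is used and nothing else changes.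
- Compounds 1, 2, 6, 7, 13 and 17 are taken as commercially available.

**Step 1**
Reactants: 1 1-bromopent-2-yne; 2 prop-2-yn-1-ol
Product: 3 octa-2,5-diyn-1-ol
Conditions: CuI, NaI, Cs2CO3, DMF, rt
Reagents that add atoms: none
Why: Copper-mediated SN2 coupling of the terminal alkyne with the propargylic bromide (copper acetylide alkylation) should give the skipped diyne without allene formation.

**Step 2**
Reactants: 3 octa-2,5-diyn-1-ol
Product: 4 (2Z,5Z)-octa-2,5-dien-1-ol
Conditions: H2 (1 atm), Ni(OAc)2·4H2O/NaBH4 (P-2 Ni), ethylenediamine, EtOH, rt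
Reagents that add atoms: none
Why: P-2 nickel semihydrogenation adds hydrogen syn to each alkyne and stops at the diene, which sets the 14Z and 17Z alkenes.

**Step 3**
Reactants: 4 (2Z,5Z)-octa-2,5-dien-1-ol
Product: 5 (2Z,5Z)-1-chloroocta-2,5-diene
Conditions: NCS, Me2S, CH2Cl2, −40 → 0 °C
Reagents that add atoms: N-chlorosuccinimide, O=C1CCC(=O)N1Cl
Why: Corey–Kim chlorination (SN2 displacement of the alkoxysulfonium ion by chloride) should convert the primary allylic alcohol into the chloride without allylic transposition or loss of Z geometry.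

**Step 4**
Reactants: 6 methyl 4-chloro-4-oxobutanoate; 7 3,3-diethoxyprop-1-yne
Product: 8 methyl 7,7-diethoxy-4-oxohept-5-ynoate
Conditions: PdCl2(PPh3)2 (2 mol%), CuI (4 mol%), Et3N, THF, rt
Reagents that add atoms: none
Why: Acyl Sonogashira coupling of an acid chloride with a terminal alkyne gives the ynone, and the methyl ester and the acetal are inert.

**Step 5**
Reactants: 8 methyl 7,7-diethoxy-4-oxohept-5-ynoate
Product: 9 methyl (R)-7,7-diethoxy-4-hydroxyhept-5-ynoate
Conditions: Ru[(R,R)-TsDPEN](p-cymene) (1 mol%), i-PrOH, rt; crude product used at once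
Reagents that add atoms: none
Why: Noyori asymmetric transfer hydrogenation of an α,β-acetylenic ketone, in which the alkynyl group plays the part of the aryl group of the usual substrates, should set C4 as R with the (R,R)-catalyst.

**Step 6**
Reactants: 9 methyl (R)-7,7-diethoxy-4-hydroxyhept-5-ynoate
Product: 10 methyl (R)-4-[(tert-butyldimethylsilyl)oxy]-7,7-diethoxyhept-5-ynoate
Conditions: TBSCl, imidazole, DMF, 0 °C → rt
Reagents that add atoms: tert-butyldimethylsilyl chloride, CC(C)(C)[Si](C)(C)Cl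
Why: Imidazole-mediated silylation of the secondary alcohol blocks O4, so the γ-hydroxy ester cannot lactonise and the oxygen stays inert in the key step.

**Step 7**
Reactants: 10 methyl (R)-4-[(tert-butyldimethylsilyl)oxy]-7,7-diethoxyhept-5-ynoate
Product: 11 methyl (4R,5Z)-4-[(tert-butyldimethylsilyl)oxy]-7,7-diethoxyhept-5-enoate
Conditions: H2 (1 atm), Lindlar catalyst, quinoline, EtOAc, rt
Reagents that add atoms: none
Why: Lindlar semihydrogenation adds hydrogen syn to the alkyne and sets the 5Z alkene, with quinoline suppressing over-reduction.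

**Step 8**
Reactants: 11 methyl (4R,5Z)-4-[(tert-butyldimethylsilyl)oxy]-7,7-diethoxyhept-5-enoate
Product: 12 methyl (4R,5Z)-4-[(tert-butyldimethylsilyl)oxy]-7-oxohept-5-enoate
Conditions: oxalic acid (cat.), wet SiO2, CH2Cl2, 0 °C
Reagents that add atoms: water, O
Why: Mild acid hydrolysis of the allylic diethyl acetal through the conjugated oxocarbenium ion frees the aldehyde under conditions cold and short enough to keep the Z geometry and the silyl ether.

**Step 9**
Reactants: 12 methyl (4R,5Z)-4-[(tert-butyldimethylsilyl)oxy]-7-oxohept-5-enoate; 13 ethynyltrimethylsilane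
Product: 15 methyl (4R,5Z,7R)-4-[(tert-butyldimethylsilyl)oxy]-7-hydroxy-9-(trimethylsilyl)non-5-en-8-ynoate, via alkynylzinc 14 (not isolated)
Conditions: (S,S)-ProPhenol (20 mol%), Me2Zn (3 equiv), Ph3P=O (40 mol%), PhMe, 0 °C; aq NH4Cl
Reagents that add atoms: none
Why: Zinc–ProPhenol catalysed asymmetric alkynylation of an α,β-unsaturated aldehyde should add the zinc acetylide to the Si face and set the temporary C7 carbinol as R under catalyst control, while the ester does not react with the alkynylzinc.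

**Step 10**
Reactants: 15 methyl (4R,5Z,7R)-4-[(tert-butyldimethylsilyl)oxy]-7-hydroxy-9-(trimethylsilyl)non-5-en-8-ynoate
Product: 16 methyl (4R,5Z,7R)-4-[(tert-butyldimethylsilyl)oxy]-7-hydroxynon-5-en-8-ynoate
Conditions: K2CO3 (0.2 equiv), MeOH, 0 °C
Reagents that add atoms: none
Why: Methoxide-induced protodesilylation cleaves only the C(sp)–Si bond and leaves the secondary silyl ether and the methyl ester untouched.

**Step 11**
Reactants: 16 methyl (4R,5Z,7R)-4-[(tert-butyldimethylsilyl)oxy]-7-hydroxynon-5-en-8-ynoate; 17 (Z)-3-iodoprop-2-enoic acid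
Product: 19 methyl (4R,5Z,7R,8Z)-4-[(tert-butyldimethylsilyl)oxy]-7-hydroxy-8-(5-oxofuran-2(5H)-ylidene)oct-5-enoate, via enynoic acid 18 (not isolated)
Conditions: PdCl2(PPh3)2 (5 mol%), CuI (10 mol%), Et3N, MeCN, rt, dark
Reagents that add atoms: none
Why: Tandem Sonogashira coupling and in situ 5-exo-dig lactonisation of the (Z)-2-en-4-ynoic acid (anti addition of the carboxylate across the metal-activated alkyne) should give the (Z)-γ-ylidenebutenolide, which fixes the C8=C9 geometry needed for the chelate in step 12.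

**Step 12**
Reactants: 5 (2Z,5Z)-1-chloroocta-2,5-diene; 19 methyl (4R,5Z,7R,8Z)-4-[(tert-butyldimethylsilyl)oxy]-7-hydroxy-8-(5-oxofuran-2(5H)-ylidene)oct-5-enoate
Product: 23 methyl (4R,5Z,7R)-4-[(tert-butyldimethylsilyl)oxy]-7-hydroxy-7-{(1S,5S)-5-hydroxy-5-[(2Z,5Z)-octa-2,5-dien-1-yl]-2-oxocyclopent-3-en-1-yl}hept-5-enoate, via allylbarium 20 (not isolated), via lactol dialkoxide 21 (not isolated), via keto enolate 22 (not isolated)
Conditions: BaI2, lithium biphenylide (2 equiv per Ba), THF, rt; 5 (2.2 equiv), −78 °C; 19, THF, −78 → −40 °C; AcOH then aq NH4Cl, −78 °C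
Reagents that add atoms: none
Why: Proposed new method: the first equivalent of the allylic barium reagent 20 deprotonates the C7 hydroxyl and the second adds through its α-carbon with retention of the 14Z geometry (known behaviour of allylic barium reagents towards carbonyl groups) to the lactone carbonyl C12, the adduct 21 expels the ring oxygen as the (Z)-enolate O9–C9=C8, and the cis-ene-1,4-dione mono-enolate 22 closes the carbocycle by attack of C8 on the new C12 ketone; the closest known reaction types are the Fujimoto–Belleau annulation of enol lactones with Grignard reagents and the alkoxide-induced rearrangement of 5-ylidenefuran-2(5H)-ones to cyclopent-4-ene-1,3-diones, here stopped at the aldol stage because the acyl group set free is a ketone. The cyclopentenone ring closes in a 5-(enolendo)-exo-trig aldol addition (equivalently the conrotatory 4π closure of a 3-oxidopentadienyl system, as in the last event of a Piancatelli rearrangement), which should be fast because the C10=C11 cis alkene inherited from the furanone holds C8 next to C12. Both new stereocentres are set by the temporary 7R carbinol: its alkoxide and the enolate oxygen O9 are held by Ba2+ in a six-membered chelate of the Fráter–Seebach type, the C12 carbonyl is met by the enolate face anti to the C6 vinyl group, and the developing C12 alkoxide joins the same cation so that O12 ends cis to the C7 side chain, which should translate 7R into 8S and 12S. The step needs lactone over methyl ester selectivity (the enol-ester carbonyl is the more electrophilic and the nucleophile is not in excess at −78 °C), 1,2 over conjugate addition and α over γ attack (both typical of allylic barium reagents) and single addition (the ketone of 22 is consumed intramolecularly). Elimination cannot run ahead of ring closure because the C7 oxygen is an alkoxide, and the C12 configuration does not depend on later equilibration at C7 or C8, since both centres are removed in step 14.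

**Step 13**
Reactants: 23 methyl (4R,5Z,7R)-4-[(tert-butyldimethylsilyl)oxy]-7-hydroxy-7-{(1S,5S)-5-hydroxy-5-[(2Z,5Z)-octa-2,5-dien-1-yl]-2-oxocyclopent-3-en-1-yl}hept-5-enoate
Product: 24 methyl (4R,5Z,7R)-4,7-dihydroxy-7-{(1S,5S)-5-hydroxy-5-[(2Z,5Z)-octa-2,5-dien-1-yl]-2-oxocyclopent-3-en-1-yl}hept-5-enoate
Conditions: HF·pyridine, pyridine, THF, 0 °C; crude product used at once
Reagents that add atoms: none
Why: Buffered fluoride cleaves the secondary silyl ether without touching the aldol, the enone or the ester, and the triol is acetylated directly so that the γ-hydroxy ester has no time to lactonise.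

**Step 14**
Reactants: 24 methyl (4R,5Z,7R)-4,7-dihydroxy-7-{(1S,5S)-5-hydroxy-5-[(2Z,5Z)-octa-2,5-dien-1-yl]-2-oxocyclopent-3-en-1-yl}hept-5-enoate
Product: 27 17,18-dehydro-clavulone I, via diacetate 25 (not isolated), via hydroxy dienone 26 (not isolated)
Conditions: Ac2O, Et3N, DMAP, CH2Cl2, 0 °C → rt
Reagents that add atoms: acetic anhydride, CC(=O)OC(C)=O
Why: DMAP-catalysed acetylation of the two secondary alcohols is followed by E1cB loss of the C7 acetate β to the C9 ketone (aldol-condensation endgame), which removes C7 and C8 as stereocentres and should give the 7E alkene with the chain anti to the C9 carbonyl, after which the tertiary C12 alcohol is acetylated under the same conditions.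

**Compound list**

1 | 1-bromopent-2-yne | CCC#CCBr | starting material
2 | prop-2-yn-1-ol | C#CCO | starting material
3 | octa-2,5-diyn-1-ol | CCC#CCC#CCO | intermediate
4 | (2Z,5Z)-octa-2,5-dien-1-ol | CC/C=C\C/C=C\CO | intermediate
5 | (2Z,5Z)-1-chloroocta-2,5-diene | CC/C=C\C/C=C\CCl | intermediate
6 | methyl 4-chloro-4-oxobutanoate | COC(=O)CCC(Cl)=O | starting material
7 | 3,3-diethoxyprop-1-yne | C#CC(OCC)OCC | starting material
8 | methyl 7,7-diethoxy-4-oxohept-5-ynoate | COC(=O)CCC(=O)C#CC(OCC)OCC | intermediate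
9 | methyl (R)-7,7-diethoxy-4-hydroxyhept-5-ynoate | COC(=O)CC[C@@H](O)C#CC(OCC)OCC | intermediate
10 | methyl (R)-4-[(tert-butyldimethylsilyl)oxy]-7,7-diethoxyhept-5-ynoate | COC(=O)CC[C@@H](O[Si](C)(C)C(C)(C)C)C#CC(OCC)OCC | intermediate
11 | methyl (4R,5Z)-4-[(tert-butyldimethylsilyl)oxy]-7,7-diethoxyhept-5-enoate | COC(=O)CC[C@@H](O[Si](C)(C)C(C)(C)C)/C=C\C(OCC)OCC | intermediate
12 | methyl (4R,5Z)-4-[(tert-butyldimethylsilyl)oxy]-7-oxohept-5-enoate | COC(=O)CC[C@@H](O[Si](C)(C)C(C)(C)C)/C=C\C=O | intermediate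
13 | ethynyltrimethylsilane | C#C[Si](C)(C)C | starting material
14 | methyl[(trimethylsilyl)ethynyl]zinc (not isolated) | C[Zn]C#C[Si](C)(C)C | intermediate
15 | methyl (4R,5Z,7R)-4-[(tert-butyldimethylsilyl)oxy]-7-hydroxy-9-(trimethylsilyl)non-5-en-8-ynoate | COC(=O)CC[C@@H](O[Si](C)(C)C(C)(C)C)/C=C\[C@@H](O)C#C[Si](C)(C)C | intermediate
16 | methyl (4R,5Z,7R)-4-[(tert-butyldimethylsilyl)oxy]-7-hydroxynon-5-en-8-ynoate | COC(=O)CC[C@@H](O[Si](C)(C)C(C)(C)C)/C=C\[C@@H](O)C#C | intermediate
17 | (Z)-3-iodoprop-2-enoic acid | OC(=O)/C=C\I | starting material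
18 | (2Z,6R,7Z,9R)-9-[(tert-butyldimethylsilyl)oxy]-6-hydroxy-12-methoxy-12-oxododeca-2,7-dien-4-ynoic acid (not isolated) | COC(=O)CC[C@@H](O[Si](C)(C)C(C)(C)C)/C=C\[C@@H](O)C#C/C=C\C(O)=O | intermediate
19 | methyl (4R,5Z,7R,8Z)-4-[(tert-butyldimethylsilyl)oxy]-7-hydroxy-8-(5-oxofuran-2(5H)-ylidene)oct-5-enoate | COC(=O)CC[C@@H](O[Si](C)(C)C(C)(C)C)/C=C\[C@@H](O)/C=C1\OC(=O)C=C1 | intermediate
20 | (2Z,5Z)-octa-2,5-dien-1-ylbarium chloride (not isolated) | CC/C=C\C/C=C\C[Ba]Cl | intermediate
21 | tetrahedral adduct of 20 at the lactone carbonyl of 19, as the bis(chlorobarium) dialkoxide, new lactol centre undefined (not isolated) | COC(=O)CC[C@@H](O[Si](C)(C)C(C)(C)C)/C=C\[C@@H]([O-])/C=C1\OC([O-])(C/C=C\C/C=C\CC)C=C1.[Ba+]Cl.[Ba+]Cl | intermediate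
22 | ring-opened cis-ene-1,4-dione as its C9 (Z)-enolate and C7 alkoxide, bis(chlorobarium) salt (not isolated) | COC(=O)CC[C@@H](O[Si](C)(C)C(C)(C)C)/C=C\[C@@H]([O-])/C=C(\[O-])/C=C\C(=O)C/C=C\C/C=C\CC.[Ba+]Cl.[Ba+]Cl | intermediate
23 | methyl (4R,5Z,7R)-4-[(tert-butyldimethylsilyl)oxy]-7-hydroxy-7-{(1S,5S)-5-hydroxy-5-[(2Z,5Z)-octa-2,5-dien-1-yl]-2-oxocyclopent-3-en-1-yl}hept-5-enoate | COC(=O)CC[C@@H](O[Si](C)(C)C(C)(C)C)/C=C\[C@@H](O)[C@@H]1C(=O)C=C[C@@]1(O)C/C=C\C/C=C\CC | intermediate
24 | methyl (4R,5Z,7R)-4,7-dihydroxy-7-{(1S,5S)-5-hydroxy-5-[(2Z,5Z)-octa-2,5-dien-1-yl]-2-oxocyclopent-3-en-1-yl}hept-5-enoate | COC(=O)CC[C@@H](O)/C=C\[C@@H](O)[C@@H]1C(=O)C=C[C@@]1(O)C/C=C\C/C=C\CC | intermediate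
25 | methyl (4R,5Z,7R)-4,7-diacetoxy-7-{(1S,5S)-5-hydroxy-5-[(2Z,5Z)-octa-2,5-dien-1-yl]-2-oxocyclopent-3-en-1-yl}hept-5-enoate (not isolated) | COC(=O)CC[C@@H](OC(C)=O)/C=C\[C@@H](OC(C)=O)[C@@H]1C(=O)C=C[C@@]1(O)C/C=C\C/C=C\CC | intermediate
26 | methyl (4R,5Z,7E)-4-acetoxy-7-{(2S)-2-hydroxy-2-[(2Z,5Z)-octa-2,5-dien-1-yl]-5-oxocyclopent-3-en-1-ylidene}hept-5-enoate (not isolated) | CC/C=C\C/C=C\C[C@]1(O)C=CC(=O)/C1=C/C=C\[C@@H](CCC(=O)OC)OC(C)=O | intermediate
27 | 17,18-dehydro-clavulone I, methyl (4R,5Z,7E)-4-acetoxy-7-{(2S)-2-acetoxy-2-[(2Z,5Z)-octa-2,5-dien-1-yl]-5-oxocyclopent-3-en-1-ylidene}hept-5-enoate | CC/C=C\C/C=C\C[C@]1(OC(C)=O)C=CC(=O)/C1=C/C=C\[C@@H](CCC(=O)OC)OC(C)=O | target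

**Step count**

Total: 14 steps. Longest linear sequence: 11 steps (6 → 27, steps 4–14); the chloride 5 is made in 3 steps and joins at step 12.

**Steps most likely to fail**

1. Step 12 (bears the label). Several processes could intervene:
- attack of the barium reagent on the methyl ester, or on the ketone released by ring opening;
- prototropic isomerisation or Z/E erosion of the skipped dienylbarium;
- silyl migration from O4 to the C7 alkoxide;
- anionic oxy-Cope rearrangement of the tertiary alkoxide on warming;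
- insufficient facial selectivity in the aldol closure.

Fallback by known chemistry, setting out from 20 (made from 5 as in step 12) and from 12, and coming back to the route at 26. Reagent 20 is added at −78 °C in THF to commercial (S)-4-[(tert-butyldimethylsilyl)oxy]cyclopent-2-en-1-one (O=C1C=C[C@@H](O[Si](C)(C)C(C)(C)C)C1). 1,2-Addition anti to the silyloxy group should give (1R,4S)-4-[(tert-butyldimethylsilyl)oxy]-1-[(2Z,5Z)-octa-2,5-dien-1-yl]cyclopent-2-en-1-ol F1. TBAF in THF should then give (1R,4S)-1-[(2Z,5Z)-octa-2,5-dien-1-yl]cyclopent-2-ene-1,4-diol F2, and MnO2 in CH2Cl2 should oxidise only the secondary allylic alcohol to (R)-4-hydroxy-4-[(2Z,5Z)-octa-2,5-dien-1-yl]cyclopent-2-en-1-one F3. The dianion of F3 (LDA, 2.2 equiv, THF, −78 °C) is treated with 12 in a classical aldol addition to give methyl (4R,5Z)-4-[(tert-butyldimethylsilyl)oxy]-7-hydroxy-7-{(5S)-5-hydroxy-5-[(2Z,5Z)-octa-2,5-dien-1-yl]-2-oxocyclopent-3-en-1-yl}hept-5-enoate F4 as a mixture at C7 and C8. HF·pyridine as in step 13 should give the triol mixture F5. The conditions of step 14 convert it into the diacetate mixture F6, which loses its C7 acetate to converge on 26 and then 27.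

2. Step 9. The Z-enal may isomerise to the E-enal at the Lewis-acidic zinc centre, and catalyst control of the C7 face may be insufficient or of the assumed sense only in part.

Fallback, setting out from 12 and 13 and coming back at 15 and 16. Lithium (trimethylsilyl)acetylide F7 (from 13 and n-BuLi, THF, −78 °C) is added to 12 at −78 °C without a Lewis acid. This should give 15 together with its C7 epimer, methyl (4R,5Z,7S)-4-[(tert-butyldimethylsilyl)oxy]-7-hydroxy-9-(trimethylsilyl)non-5-en-8-ynoate F8; the two are diastereomers and are separated by chromatography. The 7S epimer F8 is inverted by a Mitsunobu reaction (4-nitrobenzoic acid, PPh3, DIAD, THF, 0 °C) to methyl (4R,5Z,7R)-4-[(tert-butyldimethylsilyl)oxy]-7-[(4-nitrobenzoyl)oxy]-9-(trimethylsilyl)non-5-en-8-ynoate F9. K2CO3 in MeOH removes the ester and the alkynyl silyl group together and gives 16.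

3. Step 8. The Z-enal may isomerise to the E-enal, or the silyl ether may be lost, under the acid needed to hydrolyse the acetal.

Fallback, setting out from 6 and coming back at 12; the aldehyde is unveiled by neutral oxidation of a Z-allylic alcohol instead of hydrolysis of a Z-acetal. Acid chloride 6 is coupled with prop-2-yn-1-yl acetate (C#CCOC(C)=O) under the conditions of step 4 to give methyl 7-acetoxy-4-oxohept-5-ynoate F10. The conditions of step 5 should give methyl (R)-7-acetoxy-4-hydroxyhept-5-ynoate F11, those of step 6 methyl (R)-7-acetoxy-4-[(tert-butyldimethylsilyl)oxy]hept-5-ynoate F12, and those of step 7 methyl (4R,5Z)-7-acetoxy-4-[(tert-butyldimethylsilyl)oxy]hept-5-enoate F13. K2CO3 in MeOH at 0 °C removes the acetate to give methyl (4R,5Z)-4-[(tert-butyldimethylsilyl)oxy]-7-hydroxyhept-5-enoate F14. Dess–Martin periodinane buffered with NaHCO3 (CH2Cl2, 0 °C) should then give 12 with the Z geometry intact.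

**Further compounds**

F1 | step 12 | (1R,4S)-4-[(tert-butyldimethylsilyl)oxy]-1-[(2Z,5Z)-octa-2,5-dien-1-yl]cyclopent-2-en-1-ol | CC/C=C\C/C=C\C[C@]1(O)C=C[C@@H](O[Si](C)(C)C(C)(C)C)C1
F2 | step 12 | (1R,4S)-1-[(2Z,5Z)-octa-2,5-dien-1-yl]cyclopent-2-ene-1,4-diol | CC/C=C\C/C=C\C[C@]1(O)C=C[C@@H](O)C1
F3 | step 12 | (R)-4-hydroxy-4-[(2Z,5Z)-octa-2,5-dien-1-yl]cyclopent-2-en-1-one | CC/C=C\C/C=C\C[C@]1(O)C=CC(=O)C1
F4 | step 12 | methyl (4R,5Z)-4-[(tert-butyldimethylsilyl)oxy]-7-hydroxy-7-{(5S)-5-hydroxy-5-[(2Z,5Z)-octa-2,5-dien-1-yl]-2-oxocyclopent-3-en-1-yl}hept-5-enoate, mixture at C7 and C8 | COC(=O)CC[C@@H](O[Si](C)(C)C(C)(C)C)/C=C\C(O)C1C(=O)C=C[C@@]1(O)C/C=C\C/C=C\CC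
F5 | step 12 | methyl (4R,5Z)-4,7-dihydroxy-7-{(5S)-5-hydroxy-5-[(2Z,5Z)-octa-2,5-dien-1-yl]-2-oxocyclopent-3-en-1-yl}hept-5-enoate, mixture at C7 and C8 | COC(=O)CC[C@@H](O)/C=C\C(O)C1C(=O)C=C[C@@]1(O)C/C=C\C/C=C\CC
F6 | step 12 | methyl (4R,5Z)-4,7-diacetoxy-7-{(5S)-5-hydroxy-5-[(2Z,5Z)-octa-2,5-dien-1-yl]-2-oxocyclopent-3-en-1-yl}hept-5-enoate, mixture at C7 and C8 | COC(=O)CC[C@@H](OC(C)=O)/C=C\C(OC(C)=O)C1C(=O)C=C[C@@]1(O)C/C=C\C/C=C\CC
F7 | step 9 | lithium (trimethylsilyl)acetylide | [Li]C#C[Si](C)(C)C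
F8 | step 9 | methyl (4R,5Z,7S)-4-[(tert-butyldimethylsilyl)oxy]-7-hydroxy-9-(trimethylsilyl)non-5-en-8-ynoate | COC(=O)CC[C@@H](O[Si](C)(C)C(C)(C)C)/C=C\[C@H](O)C#C[Si](C)(C)C
F9 | step 9 | methyl (4R,5Z,7R)-4-[(tert-butyldimethylsilyl)oxy]-7-[(4-nitrobenzoyl)oxy]-9-(trimethylsilyl)non-5-en-8-ynoate | COC(=O)CC[C@@H](O[Si](C)(C)C(C)(C)C)/C=C\[C@@H](OC(=O)c1ccc(cc1)[N+](=O)[O-])C#C[Si](C)(C)C
F10 | step 8 | methyl 7-acetoxy-4-oxohept-5-ynoate | COC(=O)CCC(=O)C#CCOC(C)=O
F11 | step 8 | methyl (R)-7-acetoxy-4-hydroxyhept-5-ynoate | COC(=O)CC[C@@H](O)C#CCOC(C)=O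
F12 | step 8 | methyl (R)-7-acetoxy-4-[(tert-butyldimethylsilyl)oxy]hept-5-ynoate | COC(=O)CC[C@@H](O[Si](C)(C)C(C)(C)C)C#CCOC(C)=O
F13 | step 8 | methyl (4R,5Z)-7-acetoxy-4-[(tert-butyldimethylsilyl)oxy]hept-5-enoate | COC(=O)CC[C@@H](O[Si](C)(C)C(C)(C)C)/C=C\COC(C)=O
F14 | step 8 | methyl (4R,5Z)-4-[(tert-butyldimethylsilyl)oxy]-7-hydroxyhept-5-enoate | COC(=O)CC[C@@H](O[Si](C)(C)C(C)(C)C)/C=C\CO
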